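**Retrosynthetic overview**
1. Target ⇐ C6 aroylation and phenol desilylation ⇐ isopropyl addition to the C4 ketone of a cis-fused β-hydroxy ketone that already carries the C10 tiglate.
2. β-Hydroxy ketone ⇐ N–O cleavage of an isoxazoline made by an intramolecular nitrile oxide–alkene [3+2] cycloaddition, which closes the five-membered ring and sets C5 and C6 from C1.
3. Cycloheptadiene dipolarophile ⇐ ring-closing metathesis (C8=C9) of a triene built by a Z-Wittig reaction (C5=C6) and a methylenation (C9).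
4. Quaternary C1 next to C10–O ⇐ two successive dianion alkylations (MeI, then a silylpropargyl bromide) of (S)-3-hydroxy-γ-butyrolactone, the only source of chirality.
5. Ring order: seven-membered ring first (metathesis), five-membered ring second (cycloaddition).

Assumption: locants C1–C10 below are the daucane locants of the target: C1 (ring-fusion C–CH3), C2, C3, C4 (C(OH)i-Pr), C5 (ring-fusion CH), C6 (CH–O-aroyl), C7, C8 (=C–CH3), C9, C10 (CH–O-tigloyl).

**Step 1**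
Reactants: 1 (S)-3-hydroxy-γ-butyrolactone [(4S)-4-hydroxydihydrofuran-2(3H)-one]
Product: 3 (3S,4S)-4-hydroxy-3-methyldihydrofuran-2(3H)-one (methyl trans to hydroxyl), via lactone dianion 2 (not isolated)
Conditions: LiN(i-Pr)2 (2.2 equiv), THF, −78 °C; MeI, −78 to −30 °C; AcOH
Reagents that add atoms: methyl iodide, CI
Why: Fráter–Seebach-type alkylation of the alkoxide–enolate dianion, in which the C10 alkoxide (which also prevents β-elimination) shields one face so MeI enters trans to oxygen.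

**Step 2**
Reactants: 3 (3S,4S)-4-hydroxy-3-methyldihydrofuran-2(3H)-one; 4 3-bromo-1-(triisopropylsilyl)prop-1-yne
Product: 6 (3S,4S)-4-hydroxy-3-methyl-3-[3-(triisopropylsilyl)prop-2-yn-1-yl]dihydrofuran-2(3H)-one (methyl cis to hydroxyl; propargyl trans), via methyl-lactone dianion 5 (not isolated)
Conditions: LiN(i-Pr)2 (2.3 equiv), THF/DMPU, −78 to −20 °C; 4, −78 to 0 °C; AcOH
Reagents that add atoms: none
Why: A second dianion alkylation again takes place anti to the C10 alkoxide, so the reactive propargylic bromide ends trans and the methyl cis to oxygen, which fixes the quaternary C1 centre by substrate control.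

**Step 3**
Reactants: 6 (3S,4S)-4-hydroxy-3-methyl-3-[3-(triisopropylsilyl)prop-2-yn-1-yl]dihydrofuran-2(3H)-one
Product: 7 (3S,4S)-3-methyl-4-[(triisopropylsilyl)oxy]-3-[3-(triisopropylsilyl)prop-2-yn-1-yl]dihydrofuran-2(3H)-one
Conditions: i-Pr3SiOTf, 2,6-lutidine, CH2Cl2, 0 °C to rt
Reagents that add atoms: triisopropylsilyl trifluoromethanesulfonate, CC(C)[Si](C(C)C)(C(C)C)OS(=O)(=O)C(F)(F)F
Why: O-silylation with a silyl triflate masks the C10 hydroxyl (needed to avoid retro-aldol cleavage in step 6) with a bulky group that resists base-induced migration.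

**Step 4**
Reactants: 7 (3S,4S)-3-methyl-4-[(triisopropylsilyl)oxy]-3-[3-(triisopropylsilyl)prop-2-yn-1-yl]dihydrofuran-2(3H)-one
Product: 8 (3S,4S)-3-methyl-4-[(triisopropylsilyl)oxy]-3-[3-(triisopropylsilyl)prop-2-yn-1-yl]tetrahydrofuran-2-ol (lactol; anomer mixture)
Conditions: i-Bu2AlH (1.2 equiv), CH2Cl2, −78 °C; aq. sodium potassium tartrate
Reagents that add atoms: none
Why: Partial hydride reduction of the hindered lactone stops at the tetrahedral aluminate, which gives the lactol on work-up.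

**Step 5**
Reactants: 9 4-bromo-2-methylbut-1-ene
Product: 10 (3-methylbut-3-en-1-yl)triphenylphosphonium bromide
Conditions: PPh3, MeCN, reflux
Reagents that add atoms: triphenylphosphine, c1ccc(cc1)P(c1ccccc1)c1ccccc1
Why: SN2 quaternisation of the phosphine by the primary homoallylic bromide.

**Step 6**
Reactants: 8 lactol (3S,4S)-3-methyl-4-[(triisopropylsilyl)oxy]-3-[3-(triisopropylsilyl)prop-2-yn-1-yl]tetrahydrofuran-2-ol; 10 (3-methylbut-3-en-1-yl)triphenylphosphonium bromide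
Product: 11 (2S,3R,4Z)-3,7-dimethyl-2-[(triisopropylsilyl)oxy]-3-[3-(triisopropylsilyl)prop-2-yn-1-yl]octa-4,7-dien-1-ol
Conditions: 10 (3 equiv), KN(SiMe3)2 (2.9 equiv), THF, −78 to 0 °C; then 8, 0 °C to rt
Reagents that add atoms: none
Why: Wittig olefination of the lactol through its open hydroxy-aldehyde form, where the salt-free non-stabilised ylide gives the (Z)-C5=C6 alkene under kinetic control.

**Step 7**
Reactants: 11 (2S,3R,4Z)-3,7-dimethyl-2-[(triisopropylsilyl)oxy]-3-[3-(triisopropylsilyl)prop-2-yn-1-yl]octa-4,7-dien-1-ol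
Product: 13 (4Z,6R,7R)-2,6-dimethyl-7-[(triisopropylsilyl)oxy]-6-[3-(triisopropylsilyl)prop-2-yn-1-yl]nona-1,4,8-triene, via aldehyde 12 (not isolated)
Conditions: (COCl)2, DMSO, CH2Cl2, −78 °C; Et3N, to 0 °C; then Ph3P=CH2 (from Ph3PCH3Br, KN(SiMe3)2, THF), −78 °C to rt
Reagents that add atoms: methyltriphenylphosphonium bromide, C[P+](c1ccccc1)(c1ccccc1)c1ccccc1.[Br-]
Why: Swern oxidation followed in the same flask by Wittig methylenation converts C9 into the vinyl group without isolating the epimerisable α-silyloxy aldehyde.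

**Step 8**
Reactants: 13 (4Z,6R,7R)-2,6-dimethyl-7-[(triisopropylsilyl)oxy]-6-[3-(triisopropylsilyl)prop-2-yn-1-yl]nona-1,4,8-triene
Product: 14 triisopropyl({(1R,7R)-3,7-dimethyl-7-[3-(triisopropylsilyl)prop-2-yn-1-yl]cyclohepta-2,5-dien-1-yl}oxy)silane (ring C1 = C10; ring C7 = C1 of the target)
Conditions: second-generation Grubbs catalyst RuCl2(=CHPh)(PCy3)(H2IMes) (10 mol %), CH2Cl2 (2 mM), 40 °C
Reagents that add atoms: none
Why: Ring-closing metathesis of the vinyl and isopropenyl termini forms the trisubstituted C8=C9 alkene of the seven-membered ring with loss of ethene, while the Z-alkene and the shielded silylalkyne are poor partners for the catalyst.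

**Step 9**
Reactants: 14 triisopropyl({(1R,7R)-3,7-dimethyl-7-[3-(triisopropylsilyl)prop-2-yn-1-yl]cyclohepta-2,5-dien-1-yl}oxy)silane
Product: 15 (1R,7R)-3,7-dimethyl-7-(prop-2-yn-1-yl)cyclohepta-2,5-dien-1-ol
Conditions: Bu4NF (3 equiv), THF, rt to 40 °C
Reagents that add atoms: none
Why: Fluoride cleaves both the Si–O and the Si–C(sp) bond in one operation, driven by Si–F bond formation.

**Step 10**
Reactants: 15 (1R,7R)-3,7-dimethyl-7-(prop-2-yn-1-yl)cyclohepta-2,5-dien-1-ol; 16 tigloyl chloride [(2E)-2-methylbut-2-enoyl chloride]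
Product: 17 (1R,7R)-3,7-dimethyl-7-(prop-2-yn-1-yl)cyclohepta-2,5-dien-1-yl (2E)-2-methylbut-2-enoate
Conditions: 16 (1.5 equiv), pyridine, DMAP (cat.), CH2Cl2, 0 °C to rt
Reagents that add atoms: none
Why: DMAP-catalysed acylation of the only hydroxyl group installs the C10 ester with the thermodynamically stable (E)-geometry retained.

**Step 11**
Reactants: 17 (1R,7R)-3,7-dimethyl-7-(prop-2-yn-1-yl)cyclohepta-2,5-dien-1-yl (2E)-2-methylbut-2-enoate
Product: 19 (1R,7R)-3,7-dimethyl-7-(3-oxopropyl)cyclohepta-2,5-dien-1-yl (2E)-2-methylbut-2-enoate, via alkenylborane 18 (not isolated)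
Conditions: (c-C6H11)2BH (1.3 equiv), THF, 0 °C; then H2O2, aq. NaHCO3, 0 °C to rt
Reagents that add atoms: hydrogen peroxide, OO
Why: Anti-Markovnikov syn-hydroboration of the terminal alkyne by the bulky dialkylborane (far faster than reaction at the ring alkenes or the enoate) and oxidation give the enol, which tautomerises to the C4 aldehyde.

**Step 12**
Reactants: 19 (1R,7R)-3,7-dimethyl-7-(3-oxopropyl)cyclohepta-2,5-dien-1-yl (2E)-2-methylbut-2-enoate
Product: 22 (1R,5R,6R,10R)-isoxazoline: cis-fused 1,8-dimethylbicyclo[5.3.0]dec-8-ene (daucane locants) carrying a C4=N–O–C6 bridge and the 10-O-tigloyl group, via oxime 20 (not isolated), via nitrile oxide 21 (not isolated)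
Conditions: NH2OH·HCl, Et3N, CH2Cl2/MeOH, rt; then aq. NaOCl, 0 °C to rt
Reagents that add atoms: hydroxylamine hydrochloride, NO.Cl
Why: In this intramolecular nitrile oxide–alkene 1,3-dipolar (Huisgen [3+2]) cycloaddition the three-atom tether on C1 delivers C4 to C5 and O to C6 suprafacially on the tether face of the C5=C6 alkene, so the five-membered ring closes cis-fused with H5 cis to the C1 methyl and C6–O trans to H5.

**Step 13**
Reactants: 22 (1R,5R,6R,10R)-isoxazoline with C4=N–O–C6 bridge and 10-O-tigloyl group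
Product: 24 (1R,5S,6R,10R)-6-hydroxy-1,8-dimethyl-4-oxo-cis-bicyclo[5.3.0]dec-8-en-10-yl (2E)-2-methylbut-2-enoate (daucane locants), via hydroxy imine 23 (not isolated)
Conditions: SmI2 (2.5 equiv), THF, 0 °C; air; then B(OH)3, MeOH/H2O, rt
Reagents that add atoms: water, O
Why: Single-electron reductive N–O cleavage and buffered hydrolysis of the resulting imine unmask the aldol-type β-hydroxy ketone without touching C5, C6 or the esters.

**Step 14**
Reactants: 24 (1R,5S,6R,10R)-6-hydroxy-1,8-dimethyl-4-oxo-cis-bicyclo[5.3.0]dec-8-en-10-yl (2E)-2-methylbut-2-enoate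
Product: 25 (1R,4R,5S,6R,10R)-4,6-dihydroxy-4-isopropyl-1,8-dimethyl-cis-bicyclo[5.3.0]dec-8-en-10-yl (2E)-2-methylbut-2-enoate (daucane locants)
Conditions: i-PrLi (3.5 equiv), CeCl3 (3.5 equiv), THF, −78 °C; AcOH, then aq. NaHCO3
Reagents that add atoms: isopropyllithium, [Li]C(C)C
Why: 1,2-Addition of the weakly basic organocerium reagent to the cyclopentanone (faster than to the hindered enoate at −78 °C) occurs from the convex face bearing H5 and the C1 methyl, opposite the seven-membered ring, so isopropyl ends cis to H5 and the C4 hydroxyl on the concave face.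

**Step 15**
Reactants: 25 (1R,4R,5S,6R,10R)-4,6-dihydroxy-4-isopropyl-1,8-dimethyl-cis-bicyclo[5.3.0]dec-8-en-10-yl (2E)-2-methylbut-2-enoate; 26 4-[(tert-butyldimethylsilyl)oxy]benzoic acid
Product: 27 phenol-O-silylated target: (1R,4R,5S,6R,10R)-4-hydroxy-4-isopropyl-1,8-dimethyl-10-(tigloyloxy)-cis-bicyclo[5.3.0]dec-8-en-6-yl 4-[(tert-butyldimethylsilyl)oxy]benzoate (daucane locants)
Conditions: 26 (1.5 equiv), DCC, DMAP, CH2Cl2, rt to 40 °C
Reagents that add atoms: none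
Why: Steglich esterification acylates the secondary C6 hydroxyl selectively, the tertiary C4 hydroxyl being unreactive.

**Step 16**
Reactants: 27 phenol-O-silylated target
Product: 28 target: (3R,3aS,4R,8R,8aR)-3-hydroxy-6,8a-dimethyl-8-{[(2E)-2-methylbut-2-enoyl]oxy}-3-(propan-2-yl)-1,2,3,3a,4,5,8,8a-octahydroazulen-4-yl 4-hydroxybenzoate (daucane descriptors 1R,4R,5S,6R,10R)
Conditions: Bu4NF, AcOH (1:1), THF, 0 °C
Reagents that add atoms: none
Why: Buffered fluoride cleaves the aryl silyl ether and leaves both esters, the tertiary alcohol and all stereocentres untouched.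

**Compound list**
1 | (S)-3-hydroxy-γ-butyrolactone [(4S)-4-hydroxydihydrofuran-2(3H)-one] | O[C@@H]1COC(=O)C1 | starting material
2 | dilithium alkoxide–enolate (dianion) of 1 | [Li]O[C@@H]1COC(O[Li])=C1 | intermediate
3 | (3S,4S)-4-hydroxy-3-methyldihydrofuran-2(3H)-one (methyl trans to OH) | O[C@@H]1COC(=O)[C@H]1C | intermediate
4 | 3-bromo-1-(triisopropylsilyl)prop-1-yne | BrCC#C[Si](C(C)C)(C(C)C)C(C)C | starting material
5 | dilithium alkoxide–enolate (dianion) of 3 | [Li]O[C@@H]1COC(O[Li])=C1C | intermediate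
6 | (3S,4S)-4-hydroxy-3-methyl-3-[3-(triisopropylsilyl)prop-2-yn-1-yl]dihydrofuran-2(3H)-one | O[C@@H]1COC(=O)[C@@]1(C)CC#C[Si](C(C)C)(C(C)C)C(C)C | intermediate
7 | (3S,4S)-3-methyl-4-[(triisopropylsilyl)oxy]-3-[3-(triisopropylsilyl)prop-2-yn-1-yl]dihydrofuran-2(3H)-one | CC(C)[Si](C(C)C)(C(C)C)O[C@@H]1COC(=O)[C@@]1(C)CC#C[Si](C(C)C)(C(C)C)C(C)C | intermediate
8 | (3S,4S)-3-methyl-4-[(triisopropylsilyl)oxy]-3-[3-(triisopropylsilyl)prop-2-yn-1-yl]tetrahydrofuran-2-ol (anomer mixture) | CC(C)[Si](C(C)C)(C(C)C)O[C@@H]1COC(O)[C@@]1(C)CC#C[Si](C(C)C)(C(C)C)C(C)C | intermediate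
9 | 4-bromo-2-methylbut-1-ene | C=C(C)CCBr | starting material
10 | (3-methylbut-3-en-1-yl)triphenylphosphonium bromide | C=C(C)CC[P+](c1ccccc1)(c1ccccc1)c1ccccc1.[Br-] | intermediate
11 | (2S,3R,4Z)-3,7-dimethyl-2-[(triisopropylsilyl)oxy]-3-[3-(triisopropylsilyl)prop-2-yn-1-yl]octa-4,7-dien-1-ol | OC[C@@H](O[Si](C(C)C)(C(C)C)C(C)C)[C@](C)(CC#C[Si](C(C)C)(C(C)C)C(C)C)/C=C\CC(C)=C | intermediate
12 | (2S,3R,4Z)-3,7-dimethyl-2-[(triisopropylsilyl)oxy]-3-[3-(triisopropylsilyl)prop-2-yn-1-yl]octa-4,7-dienal | O=C[C@@H](O[Si](C(C)C)(C(C)C)C(C)C)[C@](C)(CC#C[Si](C(C)C)(C(C)C)C(C)C)/C=C\CC(C)=C | intermediate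
13 | (4Z,6R,7R)-2,6-dimethyl-7-[(triisopropylsilyl)oxy]-6-[3-(triisopropylsilyl)prop-2-yn-1-yl]nona-1,4,8-triene | C=C[C@@H](O[Si](C(C)C)(C(C)C)C(C)C)[C@](C)(CC#C[Si](C(C)C)(C(C)C)C(C)C)/C=C\CC(C)=C | intermediate
14 | triisopropyl({(1R,7R)-3,7-dimethyl-7-[3-(triisopropylsilyl)prop-2-yn-1-yl]cyclohepta-2,5-dien-1-yl}oxy)silane | CC(C)[Si](C(C)C)(C(C)C)O[C@@H]1C=C(C)CC=C[C@@]1(C)CC#C[Si](C(C)C)(C(C)C)C(C)C | intermediate
15 | (1R,7R)-3,7-dimethyl-7-(prop-2-yn-1-yl)cyclohepta-2,5-dien-1-ol | O[C@@H]1C=C(C)CC=C[C@@]1(C)CC#C | intermediate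
16 | tigloyl chloride [(2E)-2-methylbut-2-enoyl chloride] | C/C=C(\C)C(Cl)=O | starting material
17 | (1R,7R)-3,7-dimethyl-7-(prop-2-yn-1-yl)cyclohepta-2,5-dien-1-yl (2E)-2-methylbut-2-enoate | C/C=C(\C)C(=O)O[C@@H]1C=C(C)CC=C[C@@]1(C)CC#C | intermediate
18 | (E)-alkenyl(dicyclohexyl)borane from 17 | C/C=C(\C)C(=O)O[C@@H]1C=C(C)CC=C[C@@]1(C)C/C=C/B(C2CCCCC2)C3CCCCC3 | intermediate
19 | (1R,7R)-3,7-dimethyl-7-(3-oxopropyl)cyclohepta-2,5-dien-1-yl (2E)-2-methylbut-2-enoate | C/C=C(\C)C(=O)O[C@@H]1C=C(C)CC=C[C@@]1(C)CCC=O | intermediate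
20 | aldoxime of 19 (E/Z mixture) | C/C=C(\C)C(=O)O[C@@H]1C=C(C)CC=C[C@@]1(C)CCC=NO | intermediate
21 | nitrile oxide from 20 | C/C=C(\C)C(=O)O[C@@H]1C=C(C)CC=C[C@@]1(C)CCC#[N+][O-] | intermediate
22 | (1R,5R,6R,10R)-isoxazoline, C4=N–O–C6 bridge on the cis-fused 1,8-dimethylbicyclo[5.3.0]dec-8-ene, 10-O-tigloyl (daucane locants) | C/C=C(\C)C(=O)O[C@@H]1C=C(C)C[C@@H]3[C@@H]2[C@@]1(C)CCC2=NO3 | intermediate
23 | (1R,5R,6R,10R)-6-hydroxy-4-imino analogue of 24 (β-hydroxy imine) | C/C=C(\C)C(=O)O[C@@H]1C=C(C)C[C@@H](O)[C@@H]2[C@@]1(C)CCC2=N | intermediate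
24 | (1R,5S,6R,10R)-6-hydroxy-1,8-dimethyl-4-oxo-cis-bicyclo[5.3.0]dec-8-en-10-yl (2E)-2-methylbut-2-enoate (daucane locants) | C/C=C(\C)C(=O)O[C@@H]1C=C(C)C[C@@H](O)[C@@H]2[C@@]1(C)CCC2=O | intermediate
25 | (1R,4R,5S,6R,10R)-4,6-dihydroxy-4-isopropyl-1,8-dimethyl-cis-bicyclo[5.3.0]dec-8-en-10-yl (2E)-2-methylbut-2-enoate (daucane locants) | C/C=C(\C)C(=O)O[C@@H]1C=C(C)C[C@@H](O)[C@@H]2[C@@]1(C)CC[C@@]2(O)C(C)C | intermediate
26 | 4-[(tert-butyldimethylsilyl)oxy]benzoic acid | OC(=O)c1ccc(O[Si](C)(C)C(C)(C)C)cc1 | starting material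
27 | phenol-O-TBS target (6-O-[4-(tert-butyldimethylsilyloxy)benzoyl], 10-O-tigloyl; 1R,4R,5S,6R,10R) | C/C=C(\C)C(=O)O[C@@H]1C=C(C)C[C@@H](OC(=O)c2ccc(O[Si](C)(C)C(C)(C)C)cc2)[C@@H]2[C@@]1(C)CC[C@@]2(O)C(C)C | intermediate
28 | (3R,3aS,4R,8R,8aR)-3-hydroxy-6,8a-dimethyl-8-{[(2E)-2-methylbut-2-enoyl]oxy}-3-(propan-2-yl)-1,2,3,3a,4,5,8,8a-octahydroazulen-4-yl 4-hydroxybenzoate | C/C=C(\C)C(=O)O[C@@H]1C=C(C)C[C@@H](OC(=O)c2ccc(O)cc2)[C@@H]2[C@@]1(C)CC[C@@]2(O)C(C)C | target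

**Step count**
Total: 16 steps. Longest linear sequence: 15 steps (1 → 28 through steps 1–4 and 6–16; step 5 is a one-step side branch).

**Three steps most likely to fail**

Step 6 (Wittig on the hindered α-quaternary lactol: slow ring opening, and a possible silyl shift to the neighbouring C9 alkoxide). The fallback sets out from lactone 7 and comes back to the route at triene 13. MeNH(OMe)·HCl with i-PrMgCl opens 7 to the hydroxy Weinreb amide (2S,3S)-4-hydroxy-N-methoxy-N,2-dimethyl-3-[(triisopropylsilyl)oxy]-2-[3-(triisopropylsilyl)prop-2-yn-1-yl]butanamide F1. Dess–Martin periodinane gives the aldehyde (2S,3S)-N-methoxy-N,2-dimethyl-4-oxo-3-[(triisopropylsilyl)oxy]-2-[3-(triisopropylsilyl)prop-2-yn-1-yl]butanamide F2. Ph3P=CH2 gives the vinyl amide (2S,3R)-N-methoxy-N,2-dimethyl-3-[(triisopropylsilyl)oxy]-2-[3-(triisopropylsilyl)prop-2-yn-1-yl]pent-4-enamide F3. i-Bu2AlH at −78 °C then gives the free neopentyl aldehyde (2S,3R)-2-methyl-3-[(triisopropylsilyl)oxy]-2-[3-(triisopropylsilyl)prop-2-yn-1-yl]pent-4-enal F4, which reacts with the ylide of 10 to give 13. The two olefinations are thus run in reverse order on open-chain carbonyls, with no lactol and no alkoxide next to the silyl ether.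

Step 8 (metathesis to a trisubstituted cycloheptene next to a bulky allylic silyl ether, with a silylalkyne present). The fallback sets out from lactol 8 and comes back at cycloheptadiene 14. Wittig reaction of 8 with the ylide of [2-(2-methyl-1,3-dioxolan-2-yl)ethyl]triphenylphosphonium bromide gives (2S,3R,4Z)-3-methyl-6-(2-methyl-1,3-dioxolan-2-yl)-2-[(triisopropylsilyl)oxy]-3-[3-(triisopropylsilyl)prop-2-yn-1-yl]hex-4-en-1-ol F5. Dess–Martin oxidation gives the aldehyde (2S,3R,4Z)-3-methyl-6-(2-methyl-1,3-dioxolan-2-yl)-2-[(triisopropylsilyl)oxy]-3-[3-(triisopropylsilyl)prop-2-yn-1-yl]hex-4-enal F6. Pyridinium tosylate in wet acetone releases the keto aldehyde (2S,3R,4Z)-3-methyl-7-oxo-2-[(triisopropylsilyl)oxy]-3-[3-(triisopropylsilyl)prop-2-yn-1-yl]oct-4-enal F7. Intramolecular McMurry coupling (TiCl3(DME)1.5, Zn–Cu couple, DME, reflux, high dilution) then forms C8=C9 and gives 14.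

Step 14 (a secondary alkyl nucleophile on a hindered, enolisable β-hydroxy ketone in the presence of the tiglate: reduction, enolisation, retro-aldol or ester attack may compete). The fallback sets out from ketone 24 and comes back at diol 25. CH2=C(CH3)MgBr with CeCl3 at −78 °C adds the smaller sp2 nucleophile, which has no β-hydrogen, from the same convex face to give the isopropenyl carbinol (1R,4S,5S,6R,10R)-4,6-dihydroxy-1,8-dimethyl-4-(prop-1-en-2-yl)-cis-bicyclo[5.3.0]dec-8-en-10-yl (2E)-2-methylbut-2-enoate F8. Hydrogenation with H2 and RhCl(PPh3)3 saturates only the 1,1-disubstituted alkene and gives 25.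

**Further compounds**
F1 | step 6 | (2S,3S)-4-hydroxy-N-methoxy-N,2-dimethyl-3-[(triisopropylsilyl)oxy]-2-[3-(triisopropylsilyl)prop-2-yn-1-yl]butanamide | OC[C@@H](O[Si](C(C)C)(C(C)C)C(C)C)[C@](C)(CC#C[Si](C(C)C)(C(C)C)C(C)C)C(=O)N(C)OC
F2 | step 6 | (2S,3S)-N-methoxy-N,2-dimethyl-4-oxo-3-[(triisopropylsilyl)oxy]-2-[3-(triisopropylsilyl)prop-2-yn-1-yl]butanamide | O=C[C@@H](O[Si](C(C)C)(C(C)C)C(C)C)[C@](C)(CC#C[Si](C(C)C)(C(C)C)C(C)C)C(=O)N(C)OC
F3 | step 6 | (2S,3R)-N-methoxy-N,2-dimethyl-3-[(triisopropylsilyl)oxy]-2-[3-(triisopropylsilyl)prop-2-yn-1-yl]pent-4-enamide | C=C[C@@H](O[Si](C(C)C)(C(C)C)C(C)C)[C@](C)(CC#C[Si](C(C)C)(C(C)C)C(C)C)C(=O)N(C)OC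
F4 | step 6 | (2S,3R)-2-methyl-3-[(triisopropylsilyl)oxy]-2-[3-(triisopropylsilyl)prop-2-yn-1-yl]pent-4-enal | C=C[C@@H](O[Si](C(C)C)(C(C)C)C(C)C)[C@](C)(CC#C[Si](C(C)C)(C(C)C)C(C)C)C=O
F5 | step 8 | (2S,3R,4Z)-3-methyl-6-(2-methyl-1,3-dioxolan-2-yl)-2-[(triisopropylsilyl)oxy]-3-[3-(triisopropylsilyl)prop-2-yn-1-yl]hex-4-en-1-ol | OC[C@@H](O[Si](C(C)C)(C(C)C)C(C)C)[C@](C)(CC#C[Si](C(C)C)(C(C)C)C(C)C)/C=C\CC1(C)OCCO1
F6 | step 8 | (2S,3R,4Z)-3-methyl-6-(2-methyl-1,3-dioxolan-2-yl)-2-[(triisopropylsilyl)oxy]-3-[3-(triisopropylsilyl)prop-2-yn-1-yl]hex-4-enal | O=C[C@@H](O[Si](C(C)C)(C(C)C)C(C)C)[C@](C)(CC#C[Si](C(C)C)(C(C)C)C(C)C)/C=C\CC1(C)OCCO1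
F7 | step 8 | (2S,3R,4Z)-3-methyl-7-oxo-2-[(triisopropylsilyl)oxy]-3-[3-(triisopropylsilyl)prop-2-yn-1-yl]oct-4-enal | O=C[C@@H](O[Si](C(C)C)(C(C)C)C(C)C)[C@](C)(CC#C[Si](C(C)C)(C(C)C)C(C)C)/C=C\CC(C)=O
F8 | step 14 | (1R,4S,5S,6R,10R)-4,6-dihydroxy-1,8-dimethyl-4-(prop-1-en-2-yl)-cis-bicyclo[5.3.0]dec-8-en-10-yl (2E)-2-methylbut-2-enoate (daucane locants) | C/C=C(\C)C(=O)O[C@@H]1C=C(C)C[C@@H](O)[C@@H]2[C@@]1(C)CC[C@@]2(O)C(C)=C
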